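**Retrosynthetic overview**
- The route rests on the single, fully substituted 1,4-benzoquinone ring: C1(=O), C2(OH), C3(CH3), C4(=O), C5(OH), C6(C19 chain). Both hydroxyls are carried as ethyl vinylogous esters until the last step.
- The ring is cut 4 + 2. C1, C6, C5 and C4 come from a 3-ethoxy-4-alkylcyclobutenedione; C2 and C3 come from a 2-ethoxy-1-methylvinyl anion. Carbonyl addition forms C3–C4, then heat cleaves the four-ring bond C1–C4 and closes C1–C2.
- The cyclobutenedione comes from diethyl squarate and the C19 Grignard reagent. The chain is C13 (tridecanedioic acid) plus C6 (1-hexyne), and the E alkene comes from dissolving-metal reduction of the alkyne.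
- Ring order: the four-membered ring is bought and then expanded to the six-membered carbocycle, the only ring of the target.

Key step: step 9

Assumption: the target is treated as the drawn 2,5-dihydroxy-1,4-benzoquinone tautomer, and the geometric isomers of the bromo enol ether made in step 7 are taken to be separable by fractional distillation.

**Route**

Step 1
Reactants: 1 tridecanedioic acid
Product: 2 tridecane-1,13-diol
Conditions: BH3·THF (3 equiv), THF, 0 °C to rt; then H2O, aq. K2CO3
Reagents that add atoms: none
Why: Borane reduces carboxylic acids rapidly through acyloxyboranes (borane reduction of a carboxylic acid), so both termini should go to primary alcohols with no other function present to interfere.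

Step 2
Reactants: 2 tridecane-1,13-diol
Product: 3 13-bromotridecan-1-ol
Conditions: 48% aq. HBr (1.2 equiv), toluene, reflux
Reagents that add atoms: hydrogen bromide, Br
Why: SN2 substitution of one protonated primary hydroxyl by bromide in the two-phase toluene/aqueous HBr system, where the monobromide moves into toluene away from the acid, should stop largely at the bromo alcohol (selective monobromination of an α,ω-diol).

Step 3
Reactants: 3 13-bromotridecan-1-ol; 4 hex-1-yne
Product: 6 nonadec-14-yn-1-ol, via lithium hex-1-yn-1-ide 5 (not isolated)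
Conditions: 4 (2.5 equiv), n-BuLi (2.4 equiv), THF, −78 to 0 °C; then 3, THF/DMPU, 0 to 40 °C; then H2O
Reagents that add atoms: none
Why: SN2 alkylation of a lithium acetylide by a primary bromide in a dipolar cosolvent should join C13 and C6 into the C19 skeleton, the first equivalent of acetylide only turning the hydroxyl into a lithium alkoxide that is too weak a nucleophile in THF to compete.

Step 4
Reactants: 6 nonadec-14-yn-1-ol
Product: 7 (E)-nonadec-14-en-1-ol
Conditions: Li (excess), NH3(l)/THF 1:1, −33 °C; then solid NH4Cl
Reagents that add atoms: none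
Why: Dissolving-metal reduction of an internal alkyne runs through a vinyl radical/anion that adopts the trans arrangement before protonation, so the C14=C15 alkene should form with E geometry, and an isolated alkene is not reduced further.

Step 5
Reactants: 7 (E)-nonadec-14-en-1-ol
Product: 8 (E)-19-bromononadec-5-ene
Conditions: CBr4, PPh3, CH2Cl2, 0 °C to rt
Reagents that add atoms: carbon tetrabromide, BrC(Br)(Br)Br
Why: Appel reaction, in which the alcohol is activated as an alkoxyphosphonium ion and displaced by bromide at a primary carbon under neutral conditions that leave the E alkene untouched.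

Step 6
Reactants: 8 (E)-19-bromononadec-5-ene; 9 diethyl squarate
Product: 12 3-ethoxy-4-[(E)-nonadec-14-en-1-yl]cyclobut-3-ene-1,2-dione, via Grignard reagent 10 (not isolated), via squarate adduct 11 (not isolated)
Conditions: Mg turnings, THF, 40 °C; then added to 9, THF, −78 °C; H2O quench; crude adduct, conc. HCl (cat.), CH2Cl2, rt
Reagents that add atoms: none
Why: Grignard formation from a primary bromide, 1,2-addition to one of the two equivalent squarate carbonyls at low temperature (the alkoxide formed resists a second addition) and acid-induced ionisation of the tertiary carbinol with net loss of ethanol is the standard passage from a dialkyl squarate to a 3-alkoxy-4-alkylcyclobutenedione.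

Step 7
Reactants: 13 ethyl prop-1-enyl ether (commercial E/Z mixture)
Product: 15 (Z)-2-bromo-1-ethoxyprop-1-ene (Br and OEt on the same side), via 1,2-dibromo-1-ethoxypropane 14 (not isolated)
Conditions: Br2, CH2Cl2, −78 °C; then i-Pr2NEt, −78 °C to 40 °C; fractional distillation
Reagents that add atoms: bromine, BrBr
Why: Electrophilic bromination gives the α,β-dibromo ether whatever the geometry of 13, and amine-induced dehydrobromination through the oxocarbenium ion of the labile α-bromide removes the C2 hydrogen to give the β-bromo enol ether, in which the isomer with Br cis to OEt is expected to predominate as in the parent 2-bromovinyl ether and is isolated by distillation, its geometry to be assigned by NOE between CH3 and the vinyl H.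

Step 8
Reactants: 12 3-ethoxy-4-[(E)-nonadec-14-en-1-yl]cyclobut-3-ene-1,2-dione; 15 (Z)-2-bromo-1-ethoxyprop-1-ene
Product: 17 3-ethoxy-4-[(Z)-1-ethoxyprop-1-en-2-yl]-4-hydroxy-2-[(E)-nonadec-14-en-1-yl]cyclobut-2-en-1-one (racemic), via vinyllithium 16 (not isolated)
Conditions: 15 (1.5 equiv), t-BuLi (1.95 equiv per 15), Et2O, −78 °C; then 12 in THF, −78 °C; cold H2O quench (pH ≥ 7); Et3N-deactivated silica
Reagents that add atoms: none
Why: Bromine–lithium exchange with t-BuLi goes with retention and places Li cis to OEt, so anti-periplanar loss of lithium ethoxide is geometrically barred at −78 °C, and the vinyllithium then adds 1,2 to the ketone-like carbonyl flanked by the ethoxy-bearing carbon, not to the vinylogous-ester carbonyl next to the alkyl-bearing carbon (regioselective organolithium addition to a 3-alkoxycyclobutenedione); the new carbinol stereocentre forms racemic and is erased in step 9.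

Step 9
Reactants: 17 3-ethoxy-4-[(Z)-1-ethoxyprop-1-en-2-yl]-4-hydroxy-2-[(E)-nonadec-14-en-1-yl]cyclobut-2-en-1-one
Product: 20 2,5-diethoxy-3-methyl-6-[(E)-nonadec-14-en-1-yl]benzene-1,4-diol, via dienylketene 18 (not isolated), via cyclohexadienone 19 (not isolated)
Conditions: toluene (degassed), 110 °C, Ar, glassware pre-rinsed with Et3N; crude product taken on under Ar
Reagents that add atoms: none
Why: Heating opens the cyclobutenone by conrotatory 4π electrocyclic cleavage of the bond between the ring carbonyl carbon and the carbinol carbon, the donor hydroxyl rotating outward so that the ethoxypropenyl group lies cis to the ketene in 18. Ketene 18 then closes by a thermally allowed disrotatory 6π electrocyclisation in which the ketene carbon bonds to the CH(OEt) terminus, giving the six-membered carbocycle as cyclohexadienone 19, and enolisation of the H on the sp3 carbon gives the aromatic hydroquinone irreversibly. The closest known reaction type is the thermal ring expansion of 4-alkenyl-4-hydroxycyclobutenones to hydroquinones (Moore rearrangement). No stereocentre survives: the racemic carbinol carbon, the sp3 carbon of 19 and the enol ether geometry all vanish on aromatisation, and the remote E alkene is inert to neutral thermolysis. The step needs outward rotation of the hydroxyl (inward rotation would let OH capture the ketene as a furanone), which the strongly donating OH secures, and the substitution pattern is already fixed by the connectivity of 17, so no regiochemical choice remains.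

Step 10
Reactants: 20 2,5-diethoxy-3-methyl-6-[(E)-nonadec-14-en-1-yl]benzene-1,4-diol
Product: 21 2,5-diethoxy-3-methyl-6-[(E)-nonadec-14-en-1-yl]cyclohexa-2,5-diene-1,4-dione
Conditions: Ag2O, anhydrous Na2SO4, Et2O, rt
Reagents that add atoms: none
Why: Ag2O is a mild two-electron oxidant for electron-rich hydroquinones (hydroquinone-to-quinone oxidation) and should not touch the isolated alkene or the ethyl ethers.

Step 11
Reactants: 21 2,5-diethoxy-3-methyl-6-[(E)-nonadec-14-en-1-yl]cyclohexa-2,5-diene-1,4-dione
Product: 23 2,5-dihydroxy-3-methyl-6-[(E)-nonadec-14-en-1-yl]cyclohexa-2,5-diene-1,4-dione, via disodium salt 22 (not isolated)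
Conditions: 2 M aq. NaOH, EtOH, Ar, rt to 50 °C; then 2 M HCl to pH 2
Reagents that add atoms: sodium hydroxide, [Na+].[OH-]
Why: Each ethoxy group is a vinylogous ester, so hydroxide adds at C2 and C5 and expels ethoxide (addition–elimination, vinylogous saponification) to give a delocalised dianion that resists further attack because no ring position is free, and acidification liberates the dihydroxyquinone.

**Compound list**
1 | tridecanedioic acid | OC(=O)CCCCCCCCCCCC(=O)O | starting material
2 | tridecane-1,13-diol | OCCCCCCCCCCCCCO | intermediate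
3 | 13-bromotridecan-1-ol | OCCCCCCCCCCCCCBr | intermediate
4 | hex-1-yne | CCCCC#C | starting material
5 | lithium hex-1-yn-1-ide | [Li]C#CCCCC | intermediate (not isolated)
6 | nonadec-14-yn-1-ol | CCCCC#CCCCCCCCCCCCCCO | intermediate
7 | (E)-nonadec-14-en-1-ol | CCCC/C=C/CCCCCCCCCCCCCO | intermediate
8 | (E)-19-bromononadec-5-ene | CCCC/C=C/CCCCCCCCCCCCCBr | intermediate
9 | diethyl squarate (3,4-diethoxycyclobut-3-ene-1,2-dione) | CCOC1=C(OCC)C(=O)C1=O | starting material
10 | [(E)-nonadec-14-en-1-yl]magnesium bromide | CCCC/C=C/CCCCCCCCCCCCC[Mg]Br | intermediate (not isolated)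
11 | 2,3-diethoxy-4-hydroxy-4-[(E)-nonadec-14-en-1-yl]cyclobut-2-en-1-one (racemic) | CCCC/C=C/CCCCCCCCCCCCCC1(O)C(OCC)=C(OCC)C1=O | intermediate (not isolated)
12 | 3-ethoxy-4-[(E)-nonadec-14-en-1-yl]cyclobut-3-ene-1,2-dione | CCCC/C=C/CCCCCCCCCCCCCC1=C(OCC)C(=O)C1=O | intermediate
13 | ethyl prop-1-enyl ether (E/Z mixture) | CC=COCC | starting material
14 | 1,2-dibromo-1-ethoxypropane (diastereomer mixture) | CC(Br)C(Br)OCC | intermediate (not isolated)
15 | (Z)-2-bromo-1-ethoxyprop-1-ene | C/C(Br)=C/OCC | intermediate
16 | (1-ethoxyprop-1-en-2-yl)lithium, Li cis to OEt (formally E, because Li ranks below CH3) | C/C([Li])=C/OCC | intermediate (not isolated)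
17 | 3-ethoxy-4-[(Z)-1-ethoxyprop-1-en-2-yl]-4-hydroxy-2-[(E)-nonadec-14-en-1-yl]cyclobut-2-en-1-one (racemic) | CCCC/C=C/CCCCCCCCCCCCCC1=C(OCC)C(O)(/C(C)=C\OCC)C1=O | intermediate
18 | (3Z,5Z)-3,6-diethoxy-4-hydroxy-5-methyl-2-[(E)-nonadec-14-en-1-yl]hexa-1,3,5-trien-1-one (dienylketene) | CCCC/C=C/CCCCCCCCCCCCCC(=C=O)/C(OCC)=C(O)\C(C)=C/OCC | intermediate (not isolated)
19 | 3,6-diethoxy-4-hydroxy-5-methyl-2-[(E)-nonadec-14-en-1-yl]cyclohexa-2,4-dien-1-one (racemic at C6) | CCCC/C=C/CCCCCCCCCCCCCC1=C(OCC)C(O)=C(C)C(OCC)C1=O | intermediate (not isolated)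
20 | 2,5-diethoxy-3-methyl-6-[(E)-nonadec-14-en-1-yl]benzene-1,4-diol | CCCC/C=C/CCCCCCCCCCCCCc1c(OCC)c(O)c(C)c(OCC)c1O | intermediate
21 | 2,5-diethoxy-3-methyl-6-[(E)-nonadec-14-en-1-yl]cyclohexa-2,5-diene-1,4-dione | CCCC/C=C/CCCCCCCCCCCCCC1=C(OCC)C(=O)C(C)=C(OCC)C1=O | intermediate
22 | disodium 3-methyl-6-[(E)-nonadec-14-en-1-yl]-1,4-benzoquinone-2,5-diolate | CCCC/C=C/CCCCCCCCCCCCCC1=C([O-])C(=O)C(C)=C([O-])C1=O.[Na+].[Na+] | intermediate (not isolated)
23 | 2,5-dihydroxy-3-methyl-6-[(E)-nonadec-14-en-1-yl]cyclohexa-2,5-diene-1,4-dione | CCCC/C=C/CCCCCCCCCCCCCC1=C(O)C(=O)C(C)=C(O)C1=O | target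

**Step count**
Total steps: 11. Longest linear sequence: 10 steps (steps 1–6 and 8–11, from tridecanedioic acid); step 7 is a one-step side branch.

**Steps most likely to fail, with fallbacks**

1. Step 8. The lithium reagent may lose lithium ethoxide before it adds (above all if any geometric isomer of the bromide is carried in). It may attack the vinylogous-ester carbonyl. The tertiary allylic carbinol next to an enol ether may ionise on work-up or chromatography. The fallback sets out from 12 and comes back at 23.
   - Isopropenylmagnesium bromide (THF, −78 °C), a robust vinyl nucleophile with no β-leaving group, adds at the same carbonyl to give 3-ethoxy-4-hydroxy-2-[(E)-nonadec-14-en-1-yl]-4-(prop-1-en-2-yl)cyclobut-2-en-1-one F1.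
   - Heating in toluene at 110 °C, the parent case of the alkenyl ring expansion, should give 3-ethoxy-5-methyl-2-[(E)-nonadec-14-en-1-yl]benzene-1,4-diol F2.
   - Ag2O oxidises it to 3-ethoxy-5-methyl-2-[(E)-nonadec-14-en-1-yl]cyclohexa-2,5-diene-1,4-dione F3, which has its one free ring C–H exactly where the second oxygen is needed.
   - Excess dimethylamine in EtOH under O2 with catalytic Cu(OAc)2 should aminate that C–H oxidatively and displace the ethoxy group by addition–elimination, giving 2,5-bis(dimethylamino)-3-methyl-6-[(E)-nonadec-14-en-1-yl]cyclohexa-2,5-diene-1,4-dione F4.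
   - Hydrolysis of both vinylogous amides with dilute aqueous HCl in dioxane at 60 °C then gives 23.
   - This path also removes any dependence on the geometric purity of 15.

2. Step 9. The ketene may be captured by the free hydroxyl (inward rotation leads to a furanone), or traces of acid may ionise the carbinol before the ring opens. The fallback sets out from 17 and comes back at 20.
   - The tertiary hydroxyl is silylated with N-(trimethylsilyl)imidazole in CH2Cl2 to give 3-ethoxy-4-[(Z)-1-ethoxyprop-1-en-2-yl]-2-[(E)-nonadec-14-en-1-yl]-4-[(trimethylsilyl)oxy]cyclobut-2-en-1-one F5.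
   - The silyloxy group is still a donor that rotates outward, but it can neither add to the ketene nor ionise easily. Thermolysis in toluene or p-xylene should therefore give 2,5-diethoxy-3-methyl-6-[(E)-nonadec-14-en-1-yl]-4-[(trimethylsilyl)oxy]phenol F6.
   - Desilylation with Bu4NF in THF at 0 °C under Ar gives 20, which enters step 10 as before.

3. Step 7. The dehydrobromination may give poor control of alkene geometry, and the isomers may not separate fully, which would feed an elimination-prone lithium reagent into step 8. The fallback sets out from 13 and comes back at 16.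
   - Bromination and dehydrobromination as in step 7, without fractionation, gives 15 together with (E)-2-bromo-1-ethoxyprop-1-ene F7.
   - NaNH2 in liquid NH3 should converge both isomers by loss of HBr on 1-ethoxyprop-1-yne F8.
   - Radical hydrostannation (Bu3SnH, catalytic AIBN, 70 °C) places tin on the carbon β to oxygen and, by kinetic anti addition, cis to OEt, giving (Z)-tributyl(1-ethoxyprop-1-en-2-yl)stannane F9. This is a stable compound that can be freed of its isomer on basic alumina.
   - Tin–lithium exchange with n-BuLi in THF at −78 °C proceeds with retention and delivers 16, which is used in step 8 as before.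

**Further compounds**
F1 | step 8 | 3-ethoxy-4-hydroxy-2-[(E)-nonadec-14-en-1-yl]-4-(prop-1-en-2-yl)cyclobut-2-en-1-one (racemic) | CCCC/C=C/CCCCCCCCCCCCCC1=C(OCC)C(O)(C(C)=C)C1=O
F2 | step 8 | 3-ethoxy-5-methyl-2-[(E)-nonadec-14-en-1-yl]benzene-1,4-diol | CCCC/C=C/CCCCCCCCCCCCCc1c(OCC)c(O)c(C)cc1O
F3 | step 8 | 3-ethoxy-5-methyl-2-[(E)-nonadec-14-en-1-yl]cyclohexa-2,5-diene-1,4-dione | CCCC/C=C/CCCCCCCCCCCCCC1=C(OCC)C(=O)C(C)=CC1=O
F4 | step 8 | 2,5-bis(dimethylamino)-3-methyl-6-[(E)-nonadec-14-en-1-yl]cyclohexa-2,5-diene-1,4-dione | CCCC/C=C/CCCCCCCCCCCCCC1=C(N(C)C)C(=O)C(C)=C(N(C)C)C1=O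
F5 | step 9 | 3-ethoxy-4-[(Z)-1-ethoxyprop-1-en-2-yl]-2-[(E)-nonadec-14-en-1-yl]-4-[(trimethylsilyl)oxy]cyclobut-2-en-1-one (racemic) | CCCC/C=C/CCCCCCCCCCCCCC1=C(OCC)C(O[Si](C)(C)C)(/C(C)=C\OCC)C1=O
F6 | step 9 | 2,5-diethoxy-3-methyl-6-[(E)-nonadec-14-en-1-yl]-4-[(trimethylsilyl)oxy]phenol | CCCC/C=C/CCCCCCCCCCCCCc1c(OCC)c(O[Si](C)(C)C)c(C)c(OCC)c1O
F7 | step 7 | (E)-2-bromo-1-ethoxyprop-1-ene | C/C(Br)=C\OCC
F8 | step 7 | 1-ethoxyprop-1-yne | CC#COCC
F9 | step 7 | (Z)-tributyl(1-ethoxyprop-1-en-2-yl)stannane | C/C(=C/OCC)[Sn](CCCC)(CCCC)CCCC
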